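**Retrosynthetic overview**

1. Feature: ring A (C1 CO2Me, C3 OH, C5 OMe, C6 bearing the ketone) has its OH para to C6 and both flanking positions substituted. It is therefore the aromatised, two-electron-reduced form of a cyclohexa-2,5-dien-4-one whose C6 is spiro-bonded to the ring B phenol oxygen next to chlorine (a grisadienone).
2. Target ⇒ (MOM removal, reductive C6–O cleavage reversed) spirodienone 22. The hindered diaryl ketone bond is carried through as the CH2–C(=O) bond of a five-membered ketone.
3. 22 ⇒ coumaranone 9 + diynone 20 by a double Michael addition that forms C6–C1 and C6–C5.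
4. 9 ⇐ orcinol (chlorination, bis-MOM, ortho-lithiation/chloroacetylation, deprotection/ring closure, MOM). 20 ⇐ methoxyacetylene + methyl 4-oxobut-2-ynoate, then MnO2.
5. Ring order: ring B is bought; the furanone ring closes in step 4; ring A closes in step 11; the furanone ring is opened in step 12.

Key step: step 11

Remark: the target has no stereocentre, so no enantiocontrol is needed; the spiro centre formed in step 11 is racemic and is destroyed in step 12.
Remark: step 4 is written for ring closure through the phenol next to chlorine; closure through the other phenol would give the 5-chloro coumaranone, which the same operations carry to the same target because ring B is symmetric apart from Cl.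

**Route**

Step 1
Reactants: 1 orcinol (5-methylbenzene-1,3-diol)
Product: 2 4-chloro-5-methylbenzene-1,3-diol
Conditions: SO2Cl2 (1.0 equiv), Et2O, 0 °C to rt; crystallisation
Reagents that add atoms: sulfuryl chloride, O=S(=O)(Cl)Cl
Why: Electrophilic aromatic chlorination; C4 (para to one OH, ortho to the other) should react in preference to the doubly ortho C2, and one equivalent at 0 °C limits dichlorination.

Step 2
Reactants: 2 4-chloro-5-methylbenzene-1,3-diol
Product: 3 2-chloro-1,5-bis(methoxymethoxy)-3-methylbenzene
Conditions: MOMCl (2.5 equiv), i-Pr2NEt, CH2Cl2, 0 °C to rt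
Reagents that add atoms: chloromethyl methyl ether, COCCl
Why: MOM ether formation on both phenols installs two ortho-directing groups that also serve as protection.

Step 3
Reactants: 3 2-chloro-1,5-bis(methoxymethoxy)-3-methylbenzene; 4 2-chloro-N-methoxy-N-methylacetamide
Product: 6 2-chloro-1-[3-chloro-2,6-bis(methoxymethoxy)-4-methylphenyl]ethan-1-one, via aryllithium 5 (not isolated)
Conditions: n-BuLi, TMEDA, THF, −20 to 0 °C; then 4, −78 to −20 °C; aq NH4Cl
Reagents that add atoms: none
Why: Directed ortho-metalation at the carbon flanked by both OMOM groups (no hydrogen lies ortho to Cl, so benzyne formation is not expected), followed by Weinreb ketone synthesis, whose chelated adduct prevents over-addition.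

Step 4
Reactants: 6 2-chloro-1-[3-chloro-2,6-bis(methoxymethoxy)-4-methylphenyl]ethan-1-one
Product: 8 7-chloro-4-hydroxy-6-methylbenzofuran-3(2H)-one, via dihydroxy chloromethyl ketone 7 (not isolated)
Conditions: HCl, MeOH, 50 °C; then NaOAc (excess), reflux
Reagents that add atoms: none
Why: Acid-catalysed acetal exchange frees both phenols, and acetate then drives an intramolecular Williamson etherification (5-exo-tet); the phenol next to chlorine is the more acidic and should be the one that is ionised and closes.

Step 5
Reactants: 8 7-chloro-4-hydroxy-6-methylbenzofuran-3(2H)-one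
Product: 9 7-chloro-4-(methoxymethoxy)-6-methylbenzofuran-3(2H)-one
Conditions: MOMCl, i-Pr2NEt, CH2Cl2, 0 °C to rt
Reagents that add atoms: chloromethyl methyl ether, COCCl
Why: MOM ether formation on the remaining phenol; its hydrogen bond to the five-ring ketone is weak, so an amine base should suffice and the acidic C2 methylene is left untouched.

Step 6
Reactants: 10 3,3-diethoxyprop-1-yne; 11 methyl chloroformate
Product: 13 methyl 4,4-diethoxybut-2-ynoate, via lithium 3,3-diethoxypropynide 12 (not isolated)
Conditions: n-BuLi, THF, −78 °C; then 11, −78 to 0 °C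
Reagents that add atoms: none
Why: Deprotonation of the terminal alkyne and C-acylation of the lithium acetylide with the chloroformate gives the ynoate while the acetal masks the aldehyde.

Step 7
Reactants: 13 methyl 4,4-diethoxybut-2-ynoate
Product: 14 methyl 4-oxobut-2-ynoate
Conditions: HCO2H (neat), rt to 40 °C; volatiles removed, short-path distillation, used at once
Reagents that add atoms: formic acid, OC=O
Why: Formic acid transacetalisation (the ethoxy groups leave as ethyl formate) unmasks the aldehyde without aqueous acid, avoiding hydration of the doubly activated alkyne.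

Step 8
Reactants: 15 chloroacetaldehyde dimethyl acetal
Product: 17 methoxyacetylene (methoxyethyne), via sodium methoxyacetylide 16 (not isolated)
Conditions: NaNH2 (3 equiv), liq. NH3, −33 °C; NH3 evaporated; cold aq NaCl, −70 °C; distilled into cold THF
Reagents that add atoms: none
Why: Amide-induced elimination of methanol and HCl from the chloroacetal (the standard alkoxyacetylene synthesis) gives the acetylide, which water releases as the volatile ynol ether, free of amine.

Step 9
Reactants: 17 methoxyacetylene; 14 methyl 4-oxobut-2-ynoate
Product: 19 methyl 4-hydroxy-6-methoxyhexa-2,5-diynoate (racemic), via lithium methoxyacetylide 18 (not isolated)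
Conditions: n-BuLi (0.95 equiv), THF, −78 °C; then 14, −78 °C; sat. aq NH4Cl at −78 °C
Reagents that add atoms: none
Why: 1,2-Addition of a lithium acetylide to an aldehyde; at −78 °C the formyl group is far more reactive than the ester and lithium acetylides do not add in conjugate fashion; the carbinol is racemic and its stereocentre is removed in step 10.

Step 10
Reactants: 19 methyl 4-hydroxy-6-methoxyhexa-2,5-diynoate
Product: 20 methyl 6-methoxy-4-oxohexa-2,5-diynoate
Conditions: activated MnO2 (excess), CH2Cl2, 0 °C; filtered through Celite; solution used directly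
Reagents that add atoms: none
Why: MnO2 oxidation of a doubly propargylic alcohol to the cross-conjugated diynone under neutral, non-aqueous conditions that spare the ynol ether.

Step 11
Reactants: 9 7-chloro-4-(methoxymethoxy)-6-methylbenzofuran-3(2H)-one; 20 methyl 6-methoxy-4-oxohexa-2,5-diynoate
Product: 22 methyl 7-chloro-6'-methoxy-4-(methoxymethoxy)-6-methyl-3,4'-dioxo-3H-spiro[benzofuran-2,1'-cyclohexa[2,5]diene]-2'-carboxylate (racemic), via mono-Michael adduct 21 (not isolated)
Conditions: t-BuOK (0.2 equiv), THF/t-BuOH, −20 °C; 20 (1.2 equiv) added slowly; then rt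
Reagents that add atoms: none
Why: Proposed new method: catalytic t-BuOK converts 9 into its benzofuran-3-olate, which is nucleophilic at C2 and adds to C2 of 20 (the alkyne carbon β to the ketone and α to the ester, the most electrophilic site) to give enynone 21 after proton transfer; the remaining C2–H of 21 is then removed and the delocalised dienolate attacks the methoxy-bearing C6 of the ynone, with t-BuOH protonating the vinyl anion, so that both new bonds end on the same carbon and either order of addition leads to 22. The closest known reactions are the base-catalysed double Michael spiroannulation of 3-coumaranones with methoxyethynyl vinyl ketones (second closure 6-endo-trig) and the double hetero-Michael additions of sulfide, amines or water to penta-1,4-diyn-3-ones that give thiopyranones, pyridones and pyranones, which show that a 6-endo-dig second addition onto an ynone is feasible. Ring A is closed in that second step by 6-endo-dig conjugate addition, the smaller-ring alternative being anti-Michael. The spiro carbon is the only new stereocentre; nothing controls it, it should form racemic, and it disappears on aromatisation in step 12. The step needs C- over O-attack (a soft, aromatic-stabilised enolate, and O-adducts are vinylogous esters that can revert by addition–elimination), attack β to the ketone and not β to the ester (the ketone is the stronger acceptor), ring closure over oligomerisation of 20 (intramolecular second step, slow addition of 20 at low temperature), and the cis arrangement in 21 (E and Z forms equilibrate through the dienolate).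

Step 12
Reactants: 22 methyl 7-chloro-6'-methoxy-4-(methoxymethoxy)-6-methyl-3,4'-dioxo-3H-spiro[benzofuran-2,1'-cyclohexa[2,5]diene]-2'-carboxylate
Product: 23 methyl 2-[3-chloro-2-hydroxy-6-(methoxymethoxy)-4-methylbenzoyl]-5-hydroxy-3-methoxybenzoate
Conditions: Zn dust, AcOH, rt
Reagents that add atoms: none
Why: Dissolving-metal reduction: the spiro C–O bond is α to the C3 ketone and vinylogously γ to the dienone carbonyl, so two-electron transfer expels the aryloxide and the resulting 4-acyl-dienolate tautomerises to the ring A phenol; aryl chloride, ester and MOM ether should survive.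

Step 13
Reactants: 23 methyl 2-[3-chloro-2-hydroxy-6-(methoxymethoxy)-4-methylbenzoyl]-5-hydroxy-3-methoxybenzoate
Product: 24 monochlorosulochrin, methyl 2-(3-chloro-2,6-dihydroxy-4-methylbenzoyl)-5-hydroxy-3-methoxybenzoate
Conditions: HCl (2 M), MeOH, rt to 40 °C
Reagents that add atoms: none
Why: Acid-catalysed cleavage of the MOM acetal in methanol (no transesterification issue with the methyl ester), kept mild to avoid xanthone formation.

**Compound list**

1 | orcinol (5-methylbenzene-1,3-diol) | Cc1cc(O)cc(O)c1 | starting material
2 | 4-chloro-5-methylbenzene-1,3-diol | Cc1cc(O)cc(O)c1Cl | intermediate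
3 | 2-chloro-1,5-bis(methoxymethoxy)-3-methylbenzene | Cc1cc(OCOC)cc(OCOC)c1Cl | intermediate
4 | 2-chloro-N-methoxy-N-methylacetamide | CON(C)C(=O)CCl | starting material
5 | [3-chloro-2,6-bis(methoxymethoxy)-4-methylphenyl]lithium | [Li]c1c(OCOC)cc(C)c(Cl)c1OCOC | intermediate (not isolated)
6 | 2-chloro-1-[3-chloro-2,6-bis(methoxymethoxy)-4-methylphenyl]ethan-1-one | O=C(CCl)c1c(OCOC)cc(C)c(Cl)c1OCOC | intermediate
7 | 2-chloro-1-(3-chloro-2,6-dihydroxy-4-methylphenyl)ethan-1-one | O=C(CCl)c1c(O)cc(C)c(Cl)c1O | intermediate (not isolated)
8 | 7-chloro-4-hydroxy-6-methylbenzofuran-3(2H)-one | O=C1COc2c(Cl)c(C)cc(O)c12 | intermediate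
9 | 7-chloro-4-(methoxymethoxy)-6-methylbenzofuran-3(2H)-one | O=C1COc2c(Cl)c(C)cc(OCOC)c12 | intermediate
10 | 3,3-diethoxyprop-1-yne | C#CC(OCC)OCC | starting material
11 | methyl chloroformate | COC(=O)Cl | starting material
12 | lithium 3,3-diethoxypropynide | [Li]C#CC(OCC)OCC | intermediate (not isolated)
13 | methyl 4,4-diethoxybut-2-ynoate | COC(=O)C#CC(OCC)OCC | intermediate
14 | methyl 4-oxobut-2-ynoate | COC(=O)C#CC=O | intermediate
15 | chloroacetaldehyde dimethyl acetal | COC(CCl)OC | starting material
16 | sodium methoxyacetylide | [Na]C#COC | intermediate (not isolated)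
17 | methoxyacetylene | C#COC | intermediate
18 | lithium methoxyacetylide | [Li]C#COC | intermediate (not isolated)
19 | methyl 4-hydroxy-6-methoxyhexa-2,5-diynoate (racemic) | COC#CC(O)C#CC(=O)OC | intermediate
20 | methyl 6-methoxy-4-oxohexa-2,5-diynoate | COC#CC(=O)C#CC(=O)OC | intermediate
21 | methyl 2-[7-chloro-4-(methoxymethoxy)-6-methyl-3-oxo-2,3-dihydrobenzofuran-2-yl]-6-methoxy-4-oxohex-2-en-5-ynoate (racemic, E/Z mixture) | COC#CC(=O)C=C(C(=O)OC)C1Oc2c(Cl)c(C)cc(OCOC)c2C1=O | intermediate (not isolated)
22 | methyl 7-chloro-6'-methoxy-4-(methoxymethoxy)-6-methyl-3,4'-dioxo-3H-spiro[benzofuran-2,1'-cyclohexa[2,5]diene]-2'-carboxylate (racemic) | COC(=O)C1=CC(=O)C=C(OC)C12Oc3c(Cl)c(C)cc(OCOC)c3C2=O | intermediate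
23 | methyl 2-[3-chloro-2-hydroxy-6-(methoxymethoxy)-4-methylbenzoyl]-5-hydroxy-3-methoxybenzoate | COC(=O)c1cc(O)cc(OC)c1C(=O)c1c(OCOC)cc(C)c(Cl)c1O | intermediate
24 | monochlorosulochrin | COC(=O)c1cc(O)cc(OC)c1C(=O)c1c(O)cc(C)c(Cl)c1O | target

**Totals**

Total step count: 13. Longest linear sequence: 8 steps (1, 2, 3, 4, 5, 11, 12, 13).

**Steps most likely to fail**

1. Step 11 (Proposed new method). The enolate may attack the alkyne carbon β to the ester or react through oxygen. The diynone may oligomerise faster than the ring closes. The 6-endo-dig closure may be too slow because the linear alkyne must be bent into the ring. Fallback with known chemistry, setting out from 9 and 18 and returning at 22: lithium methoxyacetylide 18 is added at −78 °C to commercial methyl (E)-4-oxobut-2-enoate to give methyl (E)-4-hydroxy-6-methoxyhex-2-en-5-ynoate F1. MnO2 oxidation gives methyl (E)-6-methoxy-4-oxohex-2-en-5-ynoate F2, an alkoxyethynyl enone of the class established for coumaranone double Michael spiroannulation. Coumaranone 9 and F2 with catalytic t-BuOK should give methyl 7-chloro-6'-methoxy-4-(methoxymethoxy)-6-methyl-3,4'-dioxo-3H-spiro[benzofuran-2,1'-cyclohex[5]ene]-2'-carboxylate F3 as a diastereomer mixture. Dehydrogenation across C2'–C3' with DDQ in hot dioxane (the gris-enone to gris-dienone oxidation) then gives 22.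

2. Step 9. The acetylide or the product alkoxide may add in conjugate fashion to the doubly activated alkyne of 14, and 14 may oligomerise before it is trapped. Fallback with reversed polarity, setting out from 18 and returning at 19: 18 is formylated with DMF (THF, −78 °C, inverse quench into cold aq KH2PO4) to give 3-methoxypropynal F4. F4 is added at −78 °C to methyl 3-lithiopropiolate F5, made from methyl propiolate and n-BuLi at −100 °C, so that the ester sits on the nucleophile and the ynal-ester 14 is no longer needed; work-up gives 19.

3. Step 4. Ring closure may take place partly through the phenol remote from chlorine, splitting the material between two regioisomeric coumaranones. Fallback, setting out from 7 and returning at 24: no separation is attempted. The isomer 5-chloro-4-hydroxy-6-methylbenzofuran-3(2H)-one F6 is protected to 5-chloro-4-(methoxymethoxy)-6-methylbenzofuran-3(2H)-one F7. F7 is annulated with 20 as in step 11 to methyl 5-chloro-6'-methoxy-4-(methoxymethoxy)-6-methyl-3,4'-dioxo-3H-spiro[benzofuran-2,1'-cyclohexa[2,5]diene]-2'-carboxylate F8. Zn/AcOH opens F8 to methyl 2-[3-chloro-6-hydroxy-2-(methoxymethoxy)-4-methylbenzoyl]-5-hydroxy-3-methoxybenzoate F9, and acid deprotection of F9 gives the same target 24.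

**Further compounds**

F1 | step 11 | methyl (E)-4-hydroxy-6-methoxyhex-2-en-5-ynoate (racemic) | COC#CC(O)/C=C/C(=O)OC
F2 | step 11 | methyl (E)-6-methoxy-4-oxohex-2-en-5-ynoate | COC#CC(=O)/C=C/C(=O)OC
F3 | step 11 | methyl 7-chloro-6'-methoxy-4-(methoxymethoxy)-6-methyl-3,4'-dioxo-3H-spiro[benzofuran-2,1'-cyclohex[5]ene]-2'-carboxylate (racemic diastereomer mixture) | COC(=O)C1CC(=O)C=C(OC)C12Oc3c(Cl)c(C)cc(OCOC)c3C2=O
F4 | step 9 | 3-methoxypropynal | COC#CC=O
F5 | step 9 | methyl 3-lithiopropiolate | [Li]C#CC(=O)OC
F6 | step 4 | 5-chloro-4-hydroxy-6-methylbenzofuran-3(2H)-one | O=C1COc2cc(C)c(Cl)c(O)c12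
F7 | step 4 | 5-chloro-4-(methoxymethoxy)-6-methylbenzofuran-3(2H)-one | O=C1COc2cc(C)c(Cl)c(OCOC)c12
F8 | step 4 | methyl 5-chloro-6'-methoxy-4-(methoxymethoxy)-6-methyl-3,4'-dioxo-3H-spiro[benzofuran-2,1'-cyclohexa[2,5]diene]-2'-carboxylate (racemic) | COC(=O)C1=CC(=O)C=C(OC)C12Oc3cc(C)c(Cl)c(OCOC)c3C2=O
F9 | step 4 | methyl 2-[3-chloro-6-hydroxy-2-(methoxymethoxy)-4-methylbenzoyl]-5-hydroxy-3-methoxybenzoate | COC(=O)c1cc(O)cc(OC)c1C(=O)c1c(OCOC)c(Cl)c(C)cc1O
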